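## Structural features

The target is a 6-arylated apigenin: benzo ring A (C4a, C5–C8, C8a) is fused to the 4-pyranone ring C (O1, C2, C3, C4), ring B is a 4-hydroxyphenyl group on C2, and C5 and C7 carry free hydroxyls. C6 of ring A is bonded to D3 of a 4-hydroxybenzoic acid ring D (carboxyl on D1, hydroxyl on D4), so the C6–D3 bond is a biaryl bond with three ortho oxygen substituents. There is no stereocentre; the C6–D3 axis has one ortho hydrogen (D2–H), carries no descriptor and needs no control. Four phenols (one chelated to the C4 carbonyl) and a carboxylic acid make the final compound polar, acidic and easily oxidised in base, and the pyranone is opened by strong aqueous base, so all five acidic groups are best kept masked until the last step. The real difficulty is regiochemical: C6 and C8 both lie between oxygen-bearing carbons, and substitution of a preformed 5,7-dioxygenated flavone does not tell them apart reliably; the biaryl bond is also hindered. The key step uses the fact that C8a carries O1 while its neighbour C4a carries the C4 carbonyl, an ortho oxygen/acyl pair that corresponds to an aryne across C4a–C8a taking up a carboxyl oxygen and an acyl group. The C5 oxygen next to C4a polarises that aryne. Because C8a is para to C6, the phenol that precedes the aryne is mirror-symmetric, so the choice between 6-aryl and 8-aryl is settled by symmetry before ring C exists.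

## Logic of the disconnections

17 to 16: the four aryl O–CH3 bonds and the carboxyl O–C(CH3)3 bond are cut. All five masks fall to one boron Lewis acid, so the precursor has no free phenol or acid, can be chromatographed, and tolerates base, fluoride and amine. The forward step must cleave five groups completely without harming the pyranone.

16 to 14: the O1–C2 bond of ring C is cut. This opens the heterocycle to an ortho-hydroxyaryl ynone with the phenol oxygen and the acyl group on adjacent ring-A carbons. The forward step must close the six-membered ring and not the five-membered benzofuranone.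

14 to 11 and 12: O1–C8a and C4–C4a are cut together. The ortho oxygen/acyl pair is the retron of an aryne inserting into a carboxyl C–O bond, and the cut divides the molecule into the biaryl half and a half that brings C2, C3, C4 and ring B. The forward step needs oxygen at C8a and acyl at C4a, which the C5 methoxy group beside the aryne should secure, and acyl transfer must beat protonation of the aryl anion.

11 to 7: the C4a–Si bond and the O–S bond are cut. The silyl triflate goes back to an ortho-bromophenol through O-silylation, bromine–lithium exchange, O-to-C silyl shift and triflation in one flask. The forward step brings an organolithium near a tert-butyl ester, so it must run at very low temperature.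

7 to 6: the C4a–Br bond is cut. The phenol behind it is symmetric, so either free ortho position gives the same product. The forward step only has to stop at monobromination.

6 to 4: the C8a–O bond is cut. The oxygen is placed on the only ring C–H with no ortho substituent, by C–H borylation and oxidation. A Dakin-type oxidation of the corresponding benzaldehyde was rejected because the migrating carbon would have only meta oxygen donors and hydride migration to the acid would compete. The forward step needs sterically controlled site selectivity.

4 to 2 and 3: the C6–D3 biaryl bond is cut. It is made while ring A is still a simple symmetric 2,6-dimethoxyphenyl unit, which leaves two small building blocks. The forward coupling must form a tri-ortho-substituted biaryl from a boronic acid prone to protodeboronation.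

2 to 1: the ester O–C(CH3)3 bond is cut. The tert-butyl ester resists phosphate base, fluoride, amine and brief contact with organolithium at –100 °C, and leaves in the final Lewis acid step. The forward step is a simple esterification.

## Other disconnections considered

Alternative 1: Ring D is dismantled at D1–D2 and D5–D6, so that it would be built on a complete flavone. Forward, silyloxydiene A1 (the trimethylated flavone with a 3-silyloxybuta-1,3-dien-2-yl group on C6) would add methyl propiolate A2 in a normal-demand (4+2) cycloaddition to give cyclohexa-1,4-diene A3. A quinone oxidant would then aromatise A3 before deprotection.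
- In its favour: the hindered C6–D3 bond is never made by coupling at a di-ortho-oxygenated carbon, the para relation of silyloxy donor and ester is the orientation such dienes normally prefer, and aromatisation of a 1,4-diene is easy.
- Against it: the C6 side chain of A1 must first be attached to ring A, so the C6/C8 question is only moved back. The aryl group on the other inner diene carbon directs the ester to the opposite terminus and sits twisted between two methoxy groups, which should cost rate and regiocontrol. The silyl enol ether is hydrolytically labile, and the methyl ester needs its own cleavage.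
- Comparison: in mechanism the two plans are equal, as neither raises a stereochemical question. Alternative 1 is the better on one point, since it needs no metal-catalysed coupling to a hindered position. The chosen plan is the better in regiochemical security, which rests on symmetry and one directing methoxy group, and in step economy, since reaching A1 alone should take about as many steps as reaching 11.

Alternative 2: The C6–D3 bond is cut. Forward, the chelated O5–H of partially methylated flavone A4 would be joined through a CH2 acetal to a 2-bromophenol ester to give A5. Zerovalent palladium would insert into the C–Br bond at D3 and arylate C6–H, giving the methylene-bridged biaryl A6 with a temporary seven-membered dioxepine ring.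
- In its favour: A4 is a cheap flavone, so the sequence is convergent and short. The tether can reach only C6, because C4a is fully substituted. The acetal would fall in the same Lewis acid deprotection as the methyl ethers.
- Against it: the mixed diaryl formaldehyde acetal must be made by alkylating a weakly nucleophilic, hydrogen-bonded O5–H with an aryl chloromethyl ether. The arylation closes a seven-membered ring at an electron-rich C–H flanked by two oxygens, which is slower than five- or six-membered closures and lets reduction of the C–Br bond compete. The methyl ester needs separate hydrolysis.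
- Comparison: Alternative 2 is the better in step count and the equal of the chosen plan in regiocontrol at C6. The chosen plan is the better in the reliability of each bond-forming event, because its biaryl bond comes from a standard cross-coupling and not from a medium-ring C–H arylation.

Alternative 3: Ring D is cut at D2–D3 and D4–D5. Forward, ynol ether A7 (the 6-ethoxyethynyl flavone) would react with methyl coumalate A8 in an inverse-demand (4+2) cycloaddition. Extrusion of the lactone bridge from the bicyclic adduct would leave the aromatic 4-ethoxybenzoate A9.
- In its favour: aromatisation needs no oxidant. The regiochemistry follows from polarity matching, with the nucleophilic alkyne carbon on C6 of the flavone bonding to the most electrophilic pyranone carbon. The D4 oxygen arrives already protected as an ether that the final Lewis acid can cleave.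
- Against it: A7 is acid-sensitive and could lose ethylene to a ketene at the temperature the cycloaddition is likely to need. Its alkyne terminus is shielded by two methoxy groups. It presupposes a flavone functionalised selectively at C6, so the C6/C8 problem returns, and the methyl ester again needs separate cleavage.
- Comparison: Alternative 3 is the better in the redox economy of forming ring D and the equal of the chosen plan in the final deprotection. The chosen plan is the better in the stability of its intermediates and in regiocontrol on ring A.

Key step: step 6

Remark on the chemistry assumed: the C6–D3 axis is treated as stereochemically undefined (three ortho oxygens and one ortho hydrogen, no descriptor in the target), so the route has no stereochemical element to set.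

Remark on the structures: silyl triflate 11 and ynone 14 map atom for atom onto the target (silicon on the future C4a between the triflate on the future C8a and the C5 methoxy group), so neither structure needs correction. The design change is in the access to 11, where the C8a oxygen comes from C–H borylation/oxidation instead of a Dakin oxidation, and O-silylation, silyl shift and triflation run in one flask at –100 °C to protect the ester.

## Route

Step 1
Reactants: 1 3-bromo-4-methoxybenzoic acid
Product: 2 tert-butyl 3-bromo-4-methoxybenzoate
Conditions: Cl3CC(=NH)OtBu (2 equiv), BF3·OEt2 (cat.), CH2Cl2/cyclohexane, rt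
Reagents that add atoms: tert-butyl 2,2,2-trichloroacetimidate, CC(C)(C)OC(=N)C(Cl)(Cl)Cl
Why: Acid-promoted tert-butyl transfer from the imidate to the carboxyl oxygen (imidate esterification) is mild enough for the aryl bromide and the ether. The tert-butyl ester is chosen because it resists the base, fluoride and amine used later and is removed in the final BBr3 step.

Step 2
Reactants: 2 tert-butyl 3-bromo-4-methoxybenzoate; 3 (2,6-dimethoxyphenyl)boronic acid
Product: 4 tert-butyl 3-(2,6-dimethoxyphenyl)-4-methoxybenzoate
Conditions: Pd(OAc)2 (2 mol %), SPhos (4 mol %), K3PO4, toluene/H2O, 100 °C; 3 in 1.5 equiv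
Reagents that add atoms: none
Why: Suzuki–Miyaura coupling with the bulky, electron-rich 2-dicyclohexylphosphino-2′,6′-dimethoxybiphenyl ligand is the standard way to make tri-ortho-substituted biaryls from 2,6-disubstituted boronic acids. The excess of 3 compensates for protodeboronation, and the tert-butyl ester is inert to phosphate.

Step 3
Reactants: 4 tert-butyl 3-(2,6-dimethoxyphenyl)-4-methoxybenzoate
Product: 6 tert-butyl 3-(4-hydroxy-2,6-dimethoxyphenyl)-4-methoxybenzoate, via pinacol boronate 5 (not isolated)
Conditions: B2pin2 (0.6 equiv), [Ir(OMe)(cod)]2 (1.5 mol %), 4,4′-di-tert-butyl-2,2′-bipyridine (3 mol %), THF, 80 °C; then KHSO5 (Oxone, 1 equiv), acetone/H2O, rt, short contact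
Reagents that add atoms: bis(pinacolato)diboron, CC1(C)OB(OC1(C)C)B1OC(C)(C)C(C)(C)O1 (boron and pinacol are held in intermediate 5 only); potassium peroxymonosulfate, [K+].[O-]S(=O)(=O)OO (the phenol oxygen of 6)
Why: Iridium-catalysed C–H borylation is governed by sterics, and the ring-A C–H para to ring D is the only aromatic C–H in 4 with no ortho substituent (all others are ortho to methoxy, ester or aryl). Oxidation of the C–B bond by peroxymonosulfate (1,2-shift of aryl from boron to oxygen) then gives the symmetric phenol in the same flask.

Step 4
Reactants: 6 tert-butyl 3-(4-hydroxy-2,6-dimethoxyphenyl)-4-methoxybenzoate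
Product: 7 tert-butyl 3-(3-bromo-4-hydroxy-2,6-dimethoxyphenyl)-4-methoxybenzoate
Conditions: NBS (1.0 equiv), CH2Cl2, –78 → 0 °C
Reagents that add atoms: N-bromosuccinimide, O=C1CCC(=O)N1Br
Why: Electrophilic aromatic bromination goes to ring A, whose two free positions are equivalent by symmetry and activated by the ortho hydroxyl and two methoxy groups, while ring D is deactivated by the ester. One equivalent at low temperature should limit dibromination.

Step 5
Reactants: 7 tert-butyl 3-(3-bromo-4-hydroxy-2,6-dimethoxyphenyl)-4-methoxybenzoate
Product: 11 tert-butyl 3-[2,6-dimethoxy-4-(trifluoromethanesulfonyloxy)-3-(trimethylsilyl)phenyl]-4-methoxybenzoate, via aryl trimethylsilyl ether 8 (not isolated), via aryllithium 9 (not isolated), via lithium 2-silylphenoxide 10 (not isolated)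
Conditions: HMDS, THF, 70 °C, then evaporation; n-BuLi (1.1 equiv), THF, –100 → –80 °C; Tf2O (1.2 equiv), –100 → –78 °C (one flask)
Reagents that add atoms: hexamethyldisilazane, C[Si](C)(C)N[Si](C)(C)C; trifluoromethanesulfonic anhydride, O=S(=O)(OS(=O)(=O)C(F)(F)F)C(F)(F)F; n-butyllithium, [Li]CCCC (lithium is held in intermediates 9 and 10 only)
Why: This is the standard one-flask route to ortho-silylaryl triflates: O-silylation, bromine–lithium exchange, 1,3 O-to-C silyl migration (retro-Brook rearrangement) to the lithium phenoxide, and O-triflation. At –100 °C the exchange is much faster than addition of butyllithium to the remote tert-butyl ester, and the aryllithium is consumed intramolecularly.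

Step 6
Reactants: 11 tert-butyl 3-[2,6-dimethoxy-4-(trifluoromethanesulfonyloxy)-3-(trimethylsilyl)phenyl]-4-methoxybenzoate; 12 3-(4-methoxyphenyl)propiolic acid
Product: 14 tert-butyl 3-{4-hydroxy-2,6-dimethoxy-3-[3-(4-methoxyphenyl)propioloyl]phenyl}-4-methoxybenzoate, via aryne 13 (not isolated)
Conditions: CsF (4 equiv), THF, 125 °C, sealed tube; 12 in 1.3 equiv, anhydrous
Reagents that add atoms: none
Why: Fluoride attacks silicon in 11 and triflate leaves, giving aryne 13 across C4a–C8a. The cesium carboxylate of 12 adds through oxygen to C8a, the terminus remote from the C5 methoxy group, because that oxygen distorts the aryne so that C8a is the more electrophilic carbon and stabilises inductively the negative charge developing at C4a. The C4a anion then attacks the neighbouring ester carbonyl through a four-membered transition state, an anionic Fries-type 1,3 O-to-C acyl shift, which leaves the phenoxide of 14 with the new O1–C8a and C4–C4a bonds. The closest known reaction type is the insertion of arynes into the C–O bond of carboxylic acids to give ortho-hydroxyaryl ketones. No ring is closed and no stereocentre is formed. Two selectivities are needed: regioselective capture of the unsymmetrical aryne, which the C5 methoxy group secures, and acyl transfer in preference to protonation of the aryl anion, which high temperature, dry conditions and only a small excess of acid should favour. Any 14 that closes to the six-membered ring in the flask becomes 16, the product of the next step, so the crude material can be carried forward as a whole.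

Step 7
Reactants: 14 tert-butyl 3-{4-hydroxy-2,6-dimethoxy-3-[3-(4-methoxyphenyl)propioloyl]phenyl}-4-methoxybenzoate
Product: 16 tert-butyl 3-[5,7-dimethoxy-2-(4-methoxyphenyl)-4-oxo-4H-chromen-6-yl]-4-methoxybenzoate, via enaminone 15 (not isolated)
Conditions: Et2NH (5 equiv), EtOH, 60 °C
Reagents that add atoms: diethylamine, CCNCC (its atoms are held in intermediate 15 only and leave again on ring closure)
Why: Conjugate addition of the secondary amine to the ynone gives β-amino enone 15. The phenol oxygen then displaces the amine at that same β-carbon by addition–elimination, which can only give the six-membered pyranone (formally a 6-endo closure) and shuts off the 5-exo route to a benzofuranone.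

Step 8
Reactants: 16 tert-butyl 3-[5,7-dimethoxy-2-(4-methoxyphenyl)-4-oxo-4H-chromen-6-yl]-4-methoxybenzoate
Product: 17 3-[5,7-dihydroxy-2-(4-hydroxyphenyl)-4-oxo-4H-chromen-6-yl]-4-hydroxybenzoic acid
Conditions: BBr3 (12 equiv), CH2Cl2, –78 °C → rt (40 °C if needed); then H2O, 0 °C
Reagents that add atoms: none
Why: This is a global Lewis acid deprotection: boron coordinates each ether oxygen and bromide removes the methyl group, starting with the C5 ether next to the carbonyl, and the tert-butyl ester is cleaved through loss of the tert-butyl cation. Aqueous work-up hydrolyses the aryl and acyl borates to the four phenols and the acid.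

## Compound list

1 | 3-bromo-4-methoxybenzoic acid | COc1ccc(C(=O)O)cc1Br | starting material
2 | tert-butyl 3-bromo-4-methoxybenzoate | COc1ccc(C(=O)OC(C)(C)C)cc1Br | intermediate
3 | (2,6-dimethoxyphenyl)boronic acid | COc1cccc(OC)c1B(O)O | starting material
4 | tert-butyl 3-(2,6-dimethoxyphenyl)-4-methoxybenzoate | CC(C)(C)OC(=O)c1ccc(OC)c(-c2c(OC)cccc2OC)c1 | intermediate
5 | tert-butyl 3-[2,6-dimethoxy-4-(4,4,5,5-tetramethyl-1,3,2-dioxaborolan-2-yl)phenyl]-4-methoxybenzoate | CC(C)(C)OC(=O)c1ccc(OC)c(-c2c(OC)cc(B3OC(C)(C)C(C)(C)O3)cc2OC)c1 | intermediate (not isolated)
6 | tert-butyl 3-(4-hydroxy-2,6-dimethoxyphenyl)-4-methoxybenzoate | CC(C)(C)OC(=O)c1ccc(OC)c(-c2c(OC)cc(O)cc2OC)c1 | intermediate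
7 | tert-butyl 3-(3-bromo-4-hydroxy-2,6-dimethoxyphenyl)-4-methoxybenzoate | CC(C)(C)OC(=O)c1ccc(OC)c(-c2c(OC)cc(O)c(Br)c2OC)c1 | intermediate
8 | tert-butyl 3-[3-bromo-2,6-dimethoxy-4-(trimethylsilyloxy)phenyl]-4-methoxybenzoate | CC(C)(C)OC(=O)c1ccc(OC)c(-c2c(OC)cc(O[Si](C)(C)C)c(Br)c2OC)c1 | intermediate (not isolated)
9 | tert-butyl 3-[3-lithio-2,6-dimethoxy-4-(trimethylsilyloxy)phenyl]-4-methoxybenzoate | CC(C)(C)OC(=O)c1ccc(OC)c(-c2c(OC)cc(O[Si](C)(C)C)c([Li])c2OC)c1 | intermediate (not isolated)
10 | lithium 4-[5-(tert-butoxycarbonyl)-2-methoxyphenyl]-3,5-dimethoxy-2-(trimethylsilyl)phenolate | [Li+].CC(C)(C)OC(=O)c1ccc(OC)c(-c2c(OC)cc([O-])c([Si](C)(C)C)c2OC)c1 | intermediate (not isolated)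
11 | tert-butyl 3-[2,6-dimethoxy-4-(trifluoromethanesulfonyloxy)-3-(trimethylsilyl)phenyl]-4-methoxybenzoate | CC(C)(C)OC(=O)c1ccc(OC)c(-c2c(OC)cc(OS(=O)(=O)C(F)(F)F)c([Si](C)(C)C)c2OC)c1 | intermediate
12 | 3-(4-methoxyphenyl)propiolic acid | COc1ccc(C#CC(=O)O)cc1 | starting material
13 | tert-butyl 3-(3,4-didehydro-2,6-dimethoxyphenyl)-4-methoxybenzoate (aryne across the future C4a–C8a) | COC1=C(c2cc(ccc2OC)C(=O)OC(C)(C)C)C(OC)=CC#C1 | intermediate (not isolated)
14 | tert-butyl 3-{4-hydroxy-2,6-dimethoxy-3-[3-(4-methoxyphenyl)propioloyl]phenyl}-4-methoxybenzoate | CC(C)(C)OC(=O)c1ccc(OC)c(-c2c(OC)cc(O)c(C(=O)C#Cc3ccc(OC)cc3)c2OC)c1 | intermediate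
15 | tert-butyl 3-{3-[(2E)-3-(diethylamino)-3-(4-methoxyphenyl)prop-2-enoyl]-4-hydroxy-2,6-dimethoxyphenyl}-4-methoxybenzoate (E drawn as expected for a tertiary enaminone; the geometry does not affect the ring closure) | CC(C)(C)OC(=O)c1ccc(OC)c(-c2c(OC)cc(O)c(C(=O)/C=C(/N(CC)CC)c3ccc(OC)cc3)c2OC)c1 | intermediate (not isolated)
16 | tert-butyl 3-[5,7-dimethoxy-2-(4-methoxyphenyl)-4-oxo-4H-chromen-6-yl]-4-methoxybenzoate | CC(C)(C)OC(=O)c1ccc(OC)c(-c2c(OC)cc3oc(-c4ccc(OC)cc4)cc(=O)c3c2OC)c1 | intermediate
17 | 3-[5,7-dihydroxy-2-(4-hydroxyphenyl)-4-oxo-4H-chromen-6-yl]-4-hydroxybenzoic acid | O=C(O)c1ccc(O)c(-c2c(O)cc3oc(-c4ccc(O)cc4)cc(=O)c3c2O)c1 | target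

## Step count and least certain steps

Total step count: 8. Longest linear sequence: 8 steps (1 → 2 → 4 → 6 → 7 → 11 → 14 → 16 → 17); 3 and 12 are bought.

Step 6 (key step). The most likely failure is protonation of the C4a aryl anion by un-ionised acid or hydrogen fluoride before the acyl group has migrated, which would stop the sequence at simple O-arylation. The acyl shift has to pass a strained four-membered transition state at a carbanion flanked by two ortho substituents. Thermal decarboxylation of the propiolate and uncontrolled ring closure of the product phenoxide are further drains. The fallback leaves the aryne and forms C4–C4a by acylpalladium chemistry. It sets out from 6, which is iodinated with N-iodosuccinimide (1.0 equiv, CH2Cl2, –40 °C) to tert-butyl 3-(4-hydroxy-3-iodo-2,6-dimethoxyphenyl)-4-methoxybenzoate F1. Carbonylative Sonogashira coupling of F1 with 1-ethynyl-4-methoxybenzene under CO (balloon) with PdCl2(PPh3)2 in Et2NH should form ynone 14 in the flask, and the amine should close it as in step 7, so the route is rejoined at 16.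

Step 5. The most likely failure is attack of butyllithium or of the aryllithium on the tert-butyl ester, or quenching of the aryllithium before the silyl group has migrated. The ester is the only electrophile present, and the lithiated carbon is crowded between two oxygen substituents. The fallback avoids organolithium reagents and makes the C–Si bond by cross-coupling, setting out from 7. Benzylation (BnBr, K2CO3, DMF) gives tert-butyl 3-[4-(benzyloxy)-3-bromo-2,6-dimethoxyphenyl]-4-methoxybenzoate F2. Silylation with Me3SiSiMe3, Pd2(dba)3, 2-(di-tert-butylphosphino)biphenyl and LiOAc in DMF at 100 °C gives tert-butyl 3-[4-(benzyloxy)-2,6-dimethoxy-3-(trimethylsilyl)phenyl]-4-methoxybenzoate F3. Hydrogenolysis (H2, Pd/C, EtOAc) gives tert-butyl 3-[4-hydroxy-2,6-dimethoxy-3-(trimethylsilyl)phenyl]-4-methoxybenzoate F4, and Tf2O with pyridine in CH2Cl2 at 0 °C returns to the route at 11.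

Step 3. The most likely failure is erosion of site selectivity, by borylation next to the methoxy group of ring D or by a second borylation, or over-oxidation of the very electron-rich phenol by the peroxide. The fallback brings the ring-A oxygen in with the building block and reverses the polarity of the coupling. It sets out from 2, which Miyaura borylation (B2pin2, PdCl2(dppf), KOAc, dioxane, 90 °C) converts into tert-butyl 4-methoxy-3-(4,4,5,5-tetramethyl-1,3,2-dioxaborolan-2-yl)benzoate F5. Suzuki–Miyaura coupling of F5 with 4-bromo-3,5-dimethoxyphenol (assumed here to be a catalogue compound; Pd(OAc)2, SPhos, K3PO4, toluene/H2O, 100 °C) returns to the route at 6.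

Step 7. The most likely failure is competing five-membered closure of the phenoxide onto the alkyne carbon next to the carbonyl, or stalling at 15 because the ketone, flanked by two ortho substituents, is twisted out of conjugation. The fallback closes ring C by cyclodehydration of a 1,3-diketone, which can only give the pyranone. It sets out from 14, which is taken to 15 with Et2NH and hydrolysed with dilute HCl in THF to tert-butyl 3-{4-hydroxy-2,6-dimethoxy-3-[3-(4-methoxyphenyl)-3-oxopropanoyl]phenyl}-4-methoxybenzoate F6. H2SO4 in AcOH at 80 °C should close the ring and also remove the tert-butyl group, giving 3-[5,7-dimethoxy-2-(4-methoxyphenyl)-4-oxo-4H-chromen-6-yl]-4-methoxybenzoic acid F7. Treatment of F7 with BBr3 under the conditions of step 8 returns to the route at 17.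

## Further compounds

F1 | step 6 | tert-butyl 3-(4-hydroxy-3-iodo-2,6-dimethoxyphenyl)-4-methoxybenzoate | CC(C)(C)OC(=O)c1ccc(OC)c(-c2c(OC)cc(O)c(I)c2OC)c1
F2 | step 5 | tert-butyl 3-[4-(benzyloxy)-3-bromo-2,6-dimethoxyphenyl]-4-methoxybenzoate | CC(C)(C)OC(=O)c1ccc(OC)c(-c2c(OC)cc(OCc3ccccc3)c(Br)c2OC)c1
F3 | step 5 | tert-butyl 3-[4-(benzyloxy)-2,6-dimethoxy-3-(trimethylsilyl)phenyl]-4-methoxybenzoate | CC(C)(C)OC(=O)c1ccc(OC)c(-c2c(OC)cc(OCc3ccccc3)c([Si](C)(C)C)c2OC)c1
F4 | step 5 | tert-butyl 3-[4-hydroxy-2,6-dimethoxy-3-(trimethylsilyl)phenyl]-4-methoxybenzoate | CC(C)(C)OC(=O)c1ccc(OC)c(-c2c(OC)cc(O)c([Si](C)(C)C)c2OC)c1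
F5 | step 3 | tert-butyl 4-methoxy-3-(4,4,5,5-tetramethyl-1,3,2-dioxaborolan-2-yl)benzoate | CC(C)(C)OC(=O)c1ccc(OC)c(B2OC(C)(C)C(C)(C)O2)c1
F6 | step 7 | tert-butyl 3-{4-hydroxy-2,6-dimethoxy-3-[3-(4-methoxyphenyl)-3-oxopropanoyl]phenyl}-4-methoxybenzoate | CC(C)(C)OC(=O)c1ccc(OC)c(-c2c(OC)cc(O)c(C(=O)CC(=O)c3ccc(OC)cc3)c2OC)c1
F7 | step 7 | 3-[5,7-dimethoxy-2-(4-methoxyphenyl)-4-oxo-4H-chromen-6-yl]-4-methoxybenzoic acid | COc1ccc(cc1)-c1cc(=O)c2c(OC)c(-c3cc(C(=O)O)ccc3OC)c(OC)cc2o1
A1 | alternative 1 | 6-[3-(tert-butyldimethylsilyloxy)buta-1,3-dien-2-yl]-5,7-dimethoxy-2-(4-methoxyphenyl)-4H-chromen-4-one | C=C(O[Si](C)(C)C(C)(C)C)C(=C)c1c(OC)cc2oc(-c3ccc(OC)cc3)cc(=O)c2c1OC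
A2 | alternative 1 | methyl propiolate | C#CC(=O)OC
A3 | alternative 1 | methyl 4-(tert-butyldimethylsilyloxy)-5-[5,7-dimethoxy-2-(4-methoxyphenyl)-4-oxo-4H-chromen-6-yl]cyclohexa-1,4-diene-1-carboxylate | COC(=O)C1=CCC(O[Si](C)(C)C(C)(C)C)=C(C1)c1c(OC)cc2oc(-c3ccc(OC)cc3)cc(=O)c2c1OC
A4 | alternative 2 | 5-hydroxy-7-methoxy-2-(4-methoxyphenyl)-4H-chromen-4-one | COc1ccc(cc1)-c1cc(=O)c2c(O)cc(OC)cc2o1
A5 | alternative 2 | methyl 3-bromo-4-({[7-methoxy-2-(4-methoxyphenyl)-4-oxo-4H-chromen-5-yl]oxy}methoxy)benzoate | COC(=O)c1ccc(OCOc2cc(OC)cc3oc(-c4ccc(OC)cc4)cc(=O)c23)c(Br)c1
A6 | alternative 2 | methylene-bridged biaryl: O5 and the D4 oxygen joined by CH2 (dibenzo[d,f][1,3]dioxepine fused to the 7-methoxy-2-(4-methoxyphenyl)chromen-4-one, methyl ester on ring D) | COC(=O)c1ccc2OCOc3c(c(OC)cc4oc(-c5ccc(OC)cc5)cc(=O)c34)-c2c1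
A7 | alternative 3 | 6-(ethoxyethynyl)-5,7-dimethoxy-2-(4-methoxyphenyl)-4H-chromen-4-one | CCOC#Cc1c(OC)cc2oc(-c3ccc(OC)cc3)cc(=O)c2c1OC
A8 | alternative 3 | methyl coumalate (methyl 2-oxo-2H-pyran-5-carboxylate) | COC(=O)C1=COC(=O)C=C1
A9 | alternative 3 | methyl 3-[5,7-dimethoxy-2-(4-methoxyphenyl)-4-oxo-4H-chromen-6-yl]-4-ethoxybenzoate | CCOc1ccc(C(=O)OC)cc1-c1c(OC)cc2oc(-c3ccc(OC)cc3)cc(=O)c2c1OC
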